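**Retrosynthetic overview**

1. The target is a cis-(2R,3S)-2,3-dimethylchroman-4-one (chromanone numbering O1 to C8a; C1' is the side-chain methine). The strategy rests on ring A being hexasubstituted, with oxygens at C5, C7 and C8a alternating with carbons at C4a, C6 and C8.
2. Ring B is opened last: O1–C2 by a quinine-catalysed oxa-Michael closure of an o-tigloylphenol (sets C2 and C3), and C4–C4a by Friedel–Crafts acylation at the single free ring position.
3. Ring A is cut at C6–C7 and C4a–C5 (C7–C8 is broken and re-formed) to cyclobutenone 7 and siloxyalkyne 11. C6 is carried as allyl, a prenyl surrogate that survives the Lewis-acid steps and is converted by cross-metathesis in step 11.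
4. Cyclobutenone 7 comes from desymmetrised 3-propylglutaric anhydride (sets C1') by a ketene [2+2] with ethoxyacetylene; alkyne 11 comes from pent-1-en-4-yne by ynolate oxidation and silylation.
5. Order of ring formation: ring A (step 6), then ring B (step 10).

Key step: step 6

Assumption: (DHQD)2AQN is taken to open anhydride 2 to the (S)-hemiester and quinine to give the (2R)-chromanone; if either sense proves opposite, the pseudo-enantiomeric alkaloid ((DHQ)2AQN, quinidine) is used with no other change.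

**Route**

Step 1
Reactants: 1 3-propylglutaric acid
Product: 2 3-propylglutaric anhydride (4-propyloxane-2,6-dione)
Conditions: Ac2O, reflux; distil
Reagents that add atoms: none
Why: Cyclodehydration of a 1,5-diacid to the six-membered cyclic anhydride by anhydride exchange with acetic anhydride is routine and involves no stereocentre.

Step 2
Reactants: 2 3-propylglutaric anhydride
Product: 3 (3S)-3-(2-methoxy-2-oxoethyl)hexanoic acid
Conditions: (DHQD)2AQN (0.1 equiv), MeOH (10 equiv), Et2O, −40 °C
Reagents that add atoms: methanol, CO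
Why: Cinchona-alkaloid-catalysed desymmetrising methanolysis of a prochiral 3-alkylglutaric anhydride, in which the chiral amine acts as general base and directs methanol to one of the two enantiotopic carbonyl groups, sets C3 (the later C1') as S.

Step 3
Reactants: 3 (3S)-3-(2-methoxy-2-oxoethyl)hexanoic acid
Product: 4 methyl (3R)-3-(2-chloro-2-oxoethyl)hexanoate
Conditions: (COCl)2, DMF (cat.), CH2Cl2, 0 °C to rt; evaporate, use crude
Reagents that add atoms: oxalyl chloride, O=C(Cl)C(Cl)=O
Why: Acid chloride formation with oxalyl chloride under DMF catalysis runs at or below room temperature, where the hemiester does not scramble through the cyclic anhydride; the stereocentre is beta to both carbonyls and cannot epimerise (its descriptor changes from S to R only because the CIP priorities change).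

Step 4
Reactants: 4 methyl (3R)-3-(2-chloro-2-oxoethyl)hexanoate; 5 ethoxyacetylene
Product: 7 methyl (3R)-3-[(1RS)-2-ethoxy-4-oxocyclobut-2-en-1-yl]hexanoate, via ketene 6 (not isolated)
Conditions: 5 (2.5 equiv), Et3N (1.2 equiv, slow addition), Et2O, 0 °C to rt
Reagents that add atoms: none
Why: Dehydrochlorination gives aldoketene 6, which enters the known [2+2] cycloaddition of ketenes with ethoxyacetylene; the nucleophilic terminal alkyne carbon attacks the ketene carbonyl carbon, so ethoxy ends at C3 and the side chain at C4 of the cyclobutenone, whose ring stereocentre forms as a mixture and is erased in step 6.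

Step 5
Reactants: 8 pent-1-en-4-yne
Product: 11 triisopropyl(pent-4-en-1-yn-1-yloxy)silane, via lithium acetylide 9 (not isolated), via lithium ynolate 10 (not isolated)
Conditions: LiN(SiMe3)2, THF, −78 °C; t-BuOOLi (from t-BuOOH and LiN(SiMe3)2), −78 to 0 °C; i-Pr3SiOTf, −78 °C to rt
Reagents that add atoms: tert-butyl hydroperoxide, CC(C)(C)OO; triisopropylsilyl trifluoromethanesulfonate, CC(C)[Si](OS(=O)(=O)C(F)(F)F)(C(C)C)C(C)C
Why: Oxidation of a lithium acetylide with lithium tert-butyl peroxide followed by O-silylation of the ynolate with a bulky silyl triflate is the standard preparation of triisopropylsilyl ynol ethers; the acetylenic C–H is far more acidic than the skipped CH2, so the enyne is not isomerised at −78 °C.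

Step 6
Reactants: 7 methyl (3R)-3-[(1RS)-2-ethoxy-4-oxocyclobut-2-en-1-yl]hexanoate; 11 triisopropyl(pent-4-en-1-yn-1-yloxy)silane
Product: 16 methyl (3R)-3-[6-ethoxy-2-hydroxy-3-(prop-2-en-1-yl)-4-(triisopropylsilyloxy)phenyl]hexanoate, via vinylketene 12 (not isolated), via vinylcyclobutenone 13 (not isolated), via dienylketene 14 (not isolated), via cyclohexadienone 15 (not isolated)
Conditions: 11 (1.4 equiv), toluene, 110 °C, sealed tube
Reagents that add atoms: none
Why: Thermal 4π electrocyclic opening of 7 (side chain rotating outward) gives alkoxyvinylketene 12, which adds [2+2] to the electron-rich siloxyalkyne to give 13; a second 4π opening gives dienylketene 14, which closes ring A by disrotatory 6π electrocyclisation (re-forming C7–C8) to cyclohexadienone 15, and tautomerisation gives phenol 16. This is the Danheiser benzannulation of a cyclobutenone with a siloxyalkyne; 3-oxygenated 4-alkylcyclobutenones are known partners in this reaction class, though they open less readily than 3-alkyl ones. The selectivity needed is the regiochemistry of the [2+2] step, and polarity secures it: the alkyne carbon remote from oxygen (bearing allyl) bonds to the ketene carbonyl carbon (C6–C7) and the oxygen-bearing carbon bonds to the ketene alpha carbon (C5–C4a), so allyl lies between O7 and O5. Ring A is formed with every carbon carrying its final substituent (hydrogen at C4a) and with three chemically distinct oxygens: free hydroxyl at C7, silyl ether at C5, ethyl ether at C8a. No stereocentre is created, since the ring stereocentres of 7, 13 and 15 are lost on aromatisation and C1' lies outside the pericyclic array and is not epimerisable under neutral thermal conditions. Excess alkyne is used so that the bimolecular cycloaddition outruns capture of the ketenes by the product phenol.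

Step 7
Reactants: 16 methyl (3R)-3-[6-ethoxy-2-hydroxy-3-(prop-2-en-1-yl)-4-(triisopropylsilyloxy)phenyl]hexanoate
Product: 17 methyl (3R)-3-[2-(tert-butyldimethylsilyloxy)-6-ethoxy-3-(prop-2-en-1-yl)-4-(triisopropylsilyloxy)phenyl]hexanoate
Conditions: t-BuMe2SiOTf, 2,6-lutidine, CH2Cl2, 0 °C
Reagents that add atoms: tert-butyldimethylsilyl trifluoromethanesulfonate, CC(C)(C)[Si](C)(C)OS(=O)(=O)C(F)(F)F
Why: Silylation of the hindered C7 phenol with a silyl triflate and 2,6-lutidine blocks O-acylation and lactonisation at O7 in the Lewis-acid steps and is removed together with the C5 silyl ether at the end.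

Step 8
Reactants: 17 methyl (3R)-3-[2-(tert-butyldimethylsilyloxy)-6-ethoxy-3-(prop-2-en-1-yl)-4-(triisopropylsilyloxy)phenyl]hexanoate; 18 tigloyl chloride ((2E)-2-methylbut-2-enoyl chloride)
Product: 19 methyl (3R)-3-{2-(tert-butyldimethylsilyloxy)-6-ethoxy-5-[(2E)-2-methylbut-2-enoyl]-3-(prop-2-en-1-yl)-4-(triisopropylsilyloxy)phenyl}hexanoate
Conditions: SnCl4, CH2Cl2, −78 to −30 °C; cold aq. NaHCO3
Reagents that add atoms: none
Why: Friedel–Crafts acylation at C4a, the only unsubstituted ring position, activated by two ortho oxygens (O5, O8a) and one para oxygen (O7); the terminal allyl group, unlike a prenyl group, is not ionised by the HCl and SnCl4 present, and the E geometry of the acyl unit is kept.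

Step 9
Reactants: 19 methyl (3R)-3-{2-(tert-butyldimethylsilyloxy)-6-ethoxy-5-[(2E)-2-methylbut-2-enoyl]-3-(prop-2-en-1-yl)-4-(triisopropylsilyloxy)phenyl}hexanoate
Product: 21 methyl (3R)-3-{2-(tert-butyldimethylsilyloxy)-6-hydroxy-5-[(2E)-2-methylbut-2-enoyl]-3-(prop-2-en-1-yl)-4-(triisopropylsilyloxy)phenyl}hexanoate, via aryloxydichloroborane 20 (not isolated)
Conditions: BCl3 (1 M in CH2Cl2, 1.5 equiv), CH2Cl2, −78 to −20 °C; aq. NaHCO3
Reagents that add atoms: none
Why: Chelation-controlled dealkylation of an alkyl aryl ether ortho to a ketone, in which BCl3 bridges the carbonyl and the more basic, less hindered ethoxy oxygen (not the bulky, weakly basic C5 silyloxy oxygen nor the remote O7 silyl ether) and chloride removes ethyl by SN2 to give chelate 20, hydrolysed on work-up.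

Step 10
Reactants: 21 methyl (3R)-3-{2-(tert-butyldimethylsilyloxy)-6-hydroxy-5-[(2E)-2-methylbut-2-enoyl]-3-(prop-2-en-1-yl)-4-(triisopropylsilyloxy)phenyl}hexanoate
Product: 22 methyl (3R)-3-[(2R,3S)-7-(tert-butyldimethylsilyloxy)-2,3-dimethyl-4-oxo-6-(prop-2-en-1-yl)-5-(triisopropylsilyloxy)-3,4-dihydro-2H-chromen-8-yl]hexanoate
Conditions: quinine (0.2 equiv), chlorobenzene, 20 °C
Reagents that add atoms: none
Why: Cinchona-alkaloid-catalysed intramolecular oxa-Michael addition (6-endo-trig) of an o-tigloylphenol, a known route to cis-2,3-dimethylchroman-4-ones: the quinuclidine nitrogen deprotonates the C8a phenol, the chiral ion pair controls the enone face attacked by oxygen (C2, expected R with quinine), and kinetic protonation of the enol(ate) anti to the pseudo-axial C2 methyl sets C3 as S (cis); O5 is silylated, so only O8a can close ring B.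

Step 11
Reactants: 22 methyl (3R)-3-[(2R,3S)-7-(tert-butyldimethylsilyloxy)-2,3-dimethyl-4-oxo-6-(prop-2-en-1-yl)-5-(triisopropylsilyloxy)-3,4-dihydro-2H-chromen-8-yl]hexanoate; 23 2-methylbut-2-ene
Product: 24 methyl (3R)-3-[(2R,3S)-7-(tert-butyldimethylsilyloxy)-2,3-dimethyl-6-(3-methylbut-2-en-1-yl)-4-oxo-5-(triisopropylsilyloxy)-3,4-dihydro-2H-chromen-8-yl]hexanoate
Conditions: second-generation Grubbs catalyst (5 mol %), 23/CH2Cl2 (1:1), 40 °C, sealed tube
Reagents that add atoms: none
Why: Olefin cross-metathesis of a terminal allyl arene with excess 2-methylbut-2-ene is the standard conversion of allyl into prenyl; the neutral catalyst leaves the ketone, ester, silyl ethers and the C2 and C3 stereocentres untouched.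

Step 12
Reactants: 24 methyl (3R)-3-[(2R,3S)-7-(tert-butyldimethylsilyloxy)-2,3-dimethyl-6-(3-methylbut-2-en-1-yl)-4-oxo-5-(triisopropylsilyloxy)-3,4-dihydro-2H-chromen-8-yl]hexanoate
Product: 25 methyl (3R)-3-[(2R,3S)-5,7-dihydroxy-2,3-dimethyl-6-(3-methylbut-2-en-1-yl)-4-oxo-3,4-dihydro-2H-chromen-8-yl]hexanoate (CNP0068017.1)
Conditions: Bu4NF, AcOH (1:1, 2.5 equiv each), THF, 0 °C to rt
Reagents that add atoms: none
Why: Fluoride cleavage of both aryl silyl ethers; the acetic acid buffer keeps the medium non-basic, so C3 (alpha to the ketone) should not epimerise, ring B should not open by retro-oxa-Michael reaction, and the C7 phenoxide is protonated before it can lactonise onto the ester.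

**Compound list**

1 | 3-propylglutaric acid (3-propylpentanedioic acid) | CCCC(CC(=O)O)CC(=O)O | starting material
2 | 3-propylglutaric anhydride (4-propyloxane-2,6-dione) | CCCC1CC(=O)OC(=O)C1 | intermediate
3 | (3S)-3-(2-methoxy-2-oxoethyl)hexanoic acid | CCC[C@H](CC(=O)OC)CC(=O)O | intermediate
4 | methyl (3R)-3-(2-chloro-2-oxoethyl)hexanoate | CCC[C@H](CC(=O)OC)CC(Cl)=O | intermediate
5 | ethoxyacetylene | CCOC#C | starting material
6 | ketene, formed in the flask: methyl (3R)-3-(2-oxoethenyl)hexanoate | CCC[C@H](CC(=O)OC)C=C=O | intermediate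
7 | methyl (3R)-3-[(1RS)-2-ethoxy-4-oxocyclobut-2-en-1-yl]hexanoate | CCC[C@H](CC(=O)OC)C1C(=O)C=C1OCC | intermediate
8 | pent-1-en-4-yne | C=CCC#C | starting material
9 | lithium acetylide, formed in the flask: (pent-4-en-1-yn-1-yl)lithium | [Li]C#CCC=C | intermediate
10 | lithium ynolate, formed in the flask: lithium pent-4-en-1-yn-1-olate | [Li]OC#CCC=C | intermediate
11 | triisopropyl(pent-4-en-1-yn-1-yloxy)silane | C=CCC#CO[Si](C(C)C)(C(C)C)C(C)C | intermediate
12 | vinylketene, formed in the flask: methyl (3R,4Z)-5-ethoxy-7-oxo-3-propylhepta-4,6-dienoate | CCC[C@H](CC(=O)OC)/C=C(OCC)/C=C=O | intermediate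
13 | vinylcyclobutenone, formed in the flask: methyl (3R,4Z)-5-ethoxy-5-[4-oxo-3-(prop-2-en-1-yl)-2-(triisopropylsilyloxy)cyclobut-2-en-1-yl]-3-propylpent-4-enoate | CCC[C@H](CC(=O)OC)/C=C(OCC)/C1C(=O)C(CC=C)=C1O[Si](C(C)C)(C(C)C)C(C)C | intermediate
14 | dienylketene, formed in the flask: methyl (3R,4Z,6E)-5-ethoxy-9-oxo-8-(prop-2-en-1-yl)-3-propyl-7-(triisopropylsilyloxy)nona-4,6,8-trienoate | CCC[C@H](CC(=O)OC)/C=C(OCC)/C=C(O[Si](C(C)C)(C(C)C)C(C)C)\C(CC=C)=C=O | intermediate
15 | cyclohexadienone, formed in the flask: methyl (3R)-3-[2-ethoxy-6-oxo-5-(prop-2-en-1-yl)-4-(triisopropylsilyloxy)cyclohexa-2,4-dien-1-yl]hexanoate | CCC[C@H](CC(=O)OC)C1C(=O)C(CC=C)=C(O[Si](C(C)C)(C(C)C)C(C)C)C=C1OCC | intermediate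
16 | methyl (3R)-3-[6-ethoxy-2-hydroxy-3-(prop-2-en-1-yl)-4-(triisopropylsilyloxy)phenyl]hexanoate | CCC[C@H](CC(=O)OC)c1c(O)c(CC=C)c(O[Si](C(C)C)(C(C)C)C(C)C)cc1OCC | intermediate
17 | methyl (3R)-3-[2-(tert-butyldimethylsilyloxy)-6-ethoxy-3-(prop-2-en-1-yl)-4-(triisopropylsilyloxy)phenyl]hexanoate | CCC[C@H](CC(=O)OC)c1c(O[Si](C)(C)C(C)(C)C)c(CC=C)c(O[Si](C(C)C)(C(C)C)C(C)C)cc1OCC | intermediate
18 | tigloyl chloride ((2E)-2-methylbut-2-enoyl chloride) | C/C=C(\C)C(Cl)=O | starting material
19 | methyl (3R)-3-{2-(tert-butyldimethylsilyloxy)-6-ethoxy-5-[(2E)-2-methylbut-2-enoyl]-3-(prop-2-en-1-yl)-4-(triisopropylsilyloxy)phenyl}hexanoate | CCC[C@H](CC(=O)OC)c1c(O[Si](C)(C)C(C)(C)C)c(CC=C)c(O[Si](C(C)C)(C(C)C)C(C)C)c(C(=O)/C(C)=C/C)c1OCC | intermediate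
20 | aryloxydichloroborane, formed in the flask: methyl (3R)-3-{2-(tert-butyldimethylsilyloxy)-6-(dichloroboranyloxy)-5-[(2E)-2-methylbut-2-enoyl]-3-(prop-2-en-1-yl)-4-(triisopropylsilyloxy)phenyl}hexanoate | CCC[C@H](CC(=O)OC)c1c(O[Si](C)(C)C(C)(C)C)c(CC=C)c(O[Si](C(C)C)(C(C)C)C(C)C)c(C(=O)/C(C)=C/C)c1OB(Cl)Cl | intermediate
21 | methyl (3R)-3-{2-(tert-butyldimethylsilyloxy)-6-hydroxy-5-[(2E)-2-methylbut-2-enoyl]-3-(prop-2-en-1-yl)-4-(triisopropylsilyloxy)phenyl}hexanoate | CCC[C@H](CC(=O)OC)c1c(O[Si](C)(C)C(C)(C)C)c(CC=C)c(O[Si](C(C)C)(C(C)C)C(C)C)c(C(=O)/C(C)=C/C)c1O | intermediate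
22 | methyl (3R)-3-[(2R,3S)-7-(tert-butyldimethylsilyloxy)-2,3-dimethyl-4-oxo-6-(prop-2-en-1-yl)-5-(triisopropylsilyloxy)-3,4-dihydro-2H-chromen-8-yl]hexanoate | CCC[C@H](CC(=O)OC)c1c(O[Si](C)(C)C(C)(C)C)c(CC=C)c(O[Si](C(C)C)(C(C)C)C(C)C)c2c1O[C@H](C)[C@H](C)C2=O | intermediate
23 | 2-methylbut-2-ene | CC=C(C)C | starting material
24 | methyl (3R)-3-[(2R,3S)-7-(tert-butyldimethylsilyloxy)-2,3-dimethyl-6-(3-methylbut-2-en-1-yl)-4-oxo-5-(triisopropylsilyloxy)-3,4-dihydro-2H-chromen-8-yl]hexanoate | CCC[C@H](CC(=O)OC)c1c(O[Si](C)(C)C(C)(C)C)c(CC=C(C)C)c(O[Si](C(C)C)(C(C)C)C(C)C)c2c1O[C@H](C)[C@H](C)C2=O | intermediate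
25 | methyl (3R)-3-[(2R,3S)-5,7-dihydroxy-2,3-dimethyl-6-(3-methylbut-2-en-1-yl)-4-oxo-3,4-dihydro-2H-chromen-8-yl]hexanoate (CNP0068017.1) | CCC[C@H](CC(=O)OC)c1c(O)c(CC=C(C)C)c(O)c2c1O[C@H](C)[C@H](C)C2=O | target

**Step count**

Total: 12 steps. Longest linear sequence: 11 steps (steps 1–4 and 6–12, from 3-propylglutaric acid); step 5 is the one-step side branch.

**Steps most likely to fail**

Step 6 (benzannulation).
- What may go wrong: the ethoxy-stabilised cyclobutenone may open too slowly at temperatures the siloxyalkyne tolerates, so the alkyne is lost by rearrangement to a silylketene. The ketene intermediates may also be captured by the product phenol (O-acylation). Phenol 16 may partly lactonise onto its own ester; that part is reversible with MeOH/Et3N, with no stereocentre at risk.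
- Fallback: ring A is taken from the aromatic pool and only the side-chain stereocentre is made. This fallback does not branch from a route intermediate: it sets out from commercial 5,7-dihydroxy-4-propyl-2H-chromen-2-one F1 and comes back to the route at 16. Selective O-allylation of the more acidic 7-hydroxyl (allyl bromide, K2CO3, acetone) should give 5-hydroxy-7-(prop-2-en-1-yloxy)-4-propyl-2H-chromen-2-one F2. O-ethylation (EtI, K2CO3, DMF) then gives 5-ethoxy-7-(prop-2-en-1-yloxy)-4-propyl-2H-chromen-2-one F3. Aromatic Claisen rearrangement (N,N-diethylaniline, 190 °C) is expected to deliver allyl mainly to C8 of the coumarin, the position between the two ring oxygens and the future C6, giving 5-ethoxy-7-hydroxy-8-(prop-2-en-1-yl)-4-propyl-2H-chromen-2-one F4; any 6-allyl isomer is separated. Silylation (i-Pr3SiOTf, 2,6-lutidine) gives 5-ethoxy-8-(prop-2-en-1-yl)-4-propyl-7-(triisopropylsilyloxy)-2H-chromen-2-one F5. Copper hydride asymmetric conjugate reduction of the 4-substituted coumarin (Cu(OAc)2, a SEGPHOS-type bisphosphine of the enantiomer that gives 4R, (EtO)2MeSiH, t-BuOH, toluene, 0 °C) should give (4R)-5-ethoxy-8-(prop-2-en-1-yl)-4-propyl-7-(triisopropylsilyloxy)-3,4-dihydro-2H-chromen-2-one F6. Methanolysis of this lactone (MeOH, Et3N, rt) gives 16.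

Step 9 (de-ethylation).
- What may go wrong: chloride attack at silicon of the C5 silyl ether, the other oxygen ortho to the carbonyl, may compete with the slower SN2 displacement at ethyl. Lewis-acid activation of the enone may also cause unselective ring closure or chloride addition.
- Fallback: the C8a oxygen is carried as a tert-butyl ether, which is cleaved by ionisation with a protic acid and needs no chelation or chloride. It sets out from 4 and comes back at 21. tert-Butoxyacetylene F7, a known volatile ynol ether prepared by the established dehydrohalogenation route and used in solution, replaces 5 in the conditions of step 4 and should give methyl (3R)-3-(2-tert-butoxy-4-oxocyclobut-2-en-1-yl)hexanoate F8. Benzannulation with 11 as in step 6 gives methyl (3R)-3-[6-tert-butoxy-2-hydroxy-3-(prop-2-en-1-yl)-4-(triisopropylsilyloxy)phenyl]hexanoate F9. Silylation as in step 7 gives methyl (3R)-3-[6-tert-butoxy-2-(tert-butyldimethylsilyloxy)-3-(prop-2-en-1-yl)-4-(triisopropylsilyloxy)phenyl]hexanoate F10. Acylation with 18 as in step 8 gives methyl (3R)-3-{6-tert-butoxy-2-(tert-butyldimethylsilyloxy)-5-[(2E)-2-methylbut-2-enoyl]-3-(prop-2-en-1-yl)-4-(triisopropylsilyloxy)phenyl}hexanoate F11. F11 should lose 2-methylpropene on brief exposure to CF3CO2H in CH2Cl2 at 0 °C (or already under the SnCl4 conditions) to give 21.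

Step 10 (oxa-Michael closure).
- What may go wrong: poor control of the protonation that sets C3, or amine-mediated epimerisation of 22 toward the more stable trans isomer, would erode the cis:trans ratio even where the facial selectivity at C2 is good.
- Fallback: C3 is set in a separate operation by kinetic protonation. It sets out from 21, through the C3-epimer mixture that step 10 then delivers, and comes back at 22. The mixture of 22 and methyl (3R)-3-[(2R,3R)-7-(tert-butyldimethylsilyloxy)-2,3-dimethyl-4-oxo-6-(prop-2-en-1-yl)-5-(triisopropylsilyloxy)-3,4-dihydro-2H-chromen-8-yl]hexanoate F12 is converted by soft enolisation (Me3SiOTf, Et3N, CH2Cl2, 0 °C; the ester is not enolised) into the single enol silane methyl (3R)-3-[(2R)-7-(tert-butyldimethylsilyloxy)-2,3-dimethyl-6-(prop-2-en-1-yl)-5-(triisopropylsilyloxy)-4-(trimethylsilyloxy)-2H-chromen-8-yl]hexanoate F13. In F13 the C2 methyl should sit pseudo-axial to avoid allylic strain with the C3 methyl. Irreversible C-protonation (dilute aq. HCl, THF, −40 °C) anti to that methyl should therefore give the cis ketone 22, with C2 untouched.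

**Further compounds**

F1 | step 6 | 5,7-dihydroxy-4-propyl-2H-chromen-2-one (commercial) | CCCC1=CC(=O)Oc2cc(O)cc(O)c12
F2 | step 6 | 5-hydroxy-7-(prop-2-en-1-yloxy)-4-propyl-2H-chromen-2-one | CCCC1=CC(=O)Oc2cc(OCC=C)cc(O)c12
F3 | step 6 | 5-ethoxy-7-(prop-2-en-1-yloxy)-4-propyl-2H-chromen-2-one | CCCC1=CC(=O)Oc2cc(OCC=C)cc(OCC)c12
F4 | step 6 | 5-ethoxy-7-hydroxy-8-(prop-2-en-1-yl)-4-propyl-2H-chromen-2-one | CCCC1=CC(=O)Oc2c(CC=C)c(O)cc(OCC)c12
F5 | step 6 | 5-ethoxy-8-(prop-2-en-1-yl)-4-propyl-7-(triisopropylsilyloxy)-2H-chromen-2-one | CCCC1=CC(=O)Oc2c(CC=C)c(O[Si](C(C)C)(C(C)C)C(C)C)cc(OCC)c12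
F6 | step 6 | (4R)-5-ethoxy-8-(prop-2-en-1-yl)-4-propyl-7-(triisopropylsilyloxy)-3,4-dihydro-2H-chromen-2-one | CCC[C@@H]1CC(=O)Oc2c(CC=C)c(O[Si](C(C)C)(C(C)C)C(C)C)cc(OCC)c12
F7 | step 9 | tert-butoxyacetylene (2-(ethynyloxy)-2-methylpropane) | CC(C)(C)OC#C
F8 | step 9 | methyl (3R)-3-(2-tert-butoxy-4-oxocyclobut-2-en-1-yl)hexanoate | CCC[C@H](CC(=O)OC)C1C(=O)C=C1OC(C)(C)C
F9 | step 9 | methyl (3R)-3-[6-tert-butoxy-2-hydroxy-3-(prop-2-en-1-yl)-4-(triisopropylsilyloxy)phenyl]hexanoate | CCC[C@H](CC(=O)OC)c1c(O)c(CC=C)c(O[Si](C(C)C)(C(C)C)C(C)C)cc1OC(C)(C)C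
F10 | step 9 | methyl (3R)-3-[6-tert-butoxy-2-(tert-butyldimethylsilyloxy)-3-(prop-2-en-1-yl)-4-(triisopropylsilyloxy)phenyl]hexanoate | CCC[C@H](CC(=O)OC)c1c(O[Si](C)(C)C(C)(C)C)c(CC=C)c(O[Si](C(C)C)(C(C)C)C(C)C)cc1OC(C)(C)C
F11 | step 9 | methyl (3R)-3-{6-tert-butoxy-2-(tert-butyldimethylsilyloxy)-5-[(2E)-2-methylbut-2-enoyl]-3-(prop-2-en-1-yl)-4-(triisopropylsilyloxy)phenyl}hexanoate | CCC[C@H](CC(=O)OC)c1c(O[Si](C)(C)C(C)(C)C)c(CC=C)c(O[Si](C(C)C)(C(C)C)C(C)C)c(C(=O)/C(C)=C/C)c1OC(C)(C)C
F12 | step 10 | methyl (3R)-3-[(2R,3R)-7-(tert-butyldimethylsilyloxy)-2,3-dimethyl-4-oxo-6-(prop-2-en-1-yl)-5-(triisopropylsilyloxy)-3,4-dihydro-2H-chromen-8-yl]hexanoate | CCC[C@H](CC(=O)OC)c1c(O[Si](C)(C)C(C)(C)C)c(CC=C)c(O[Si](C(C)C)(C(C)C)C(C)C)c2c1O[C@H](C)[C@@H](C)C2=O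
F13 | step 10 | methyl (3R)-3-[(2R)-7-(tert-butyldimethylsilyloxy)-2,3-dimethyl-6-(prop-2-en-1-yl)-5-(triisopropylsilyloxy)-4-(trimethylsilyloxy)-2H-chromen-8-yl]hexanoate | CCC[C@H](CC(=O)OC)c1c(O[Si](C)(C)C(C)(C)C)c(CC=C)c(O[Si](C(C)C)(C(C)C)C(C)C)c2c1O[C@H](C)C(C)=C2O[Si](C)(C)C
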